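## Retrosynthetic overview
1. Target 6 ⇐ protected sulfate salt 4, by removing three aryl acetates and exchanging the cation for H+.
2. 4 ⇐ apigenin triacetate 2, by disconnecting C3–O. The C3–H bond becomes C3–OSO3(−) in one oxidative step, so O3 and the sulfate arrive together and the four hydroxyls of kaempferol never need to be told apart.
3. 2 ⇐ apigenin 1 (a bulk nutraceutical) by peracetylation.
4. Rings A, B and C are bought intact in 1. The only ring made is the five-membered cyclic sulfate of 3, which closes on C2=C3 and opens again in the same flask.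

Assumption: the target has no stereocentre and is achiral, so no enantiocontrol is needed, and it is delivered in the hydrogen sulfate (free acid) form as drawn.

## Route

Step 1
Reactants: 1 apigenin (4',5,7-trihydroxyflavone)
Product: 2 4',5,7-tri-O-acetylapigenin
Conditions: Ac2O (6 equiv), pyridine, DMAP (5 mol %), 20 → 50 °C
Reagents that add atoms: acetic anhydride, CC(=O)OC(C)=O
Why: DMAP-catalysed nucleophilic O-acylation (Steglich-type peracetylation) caps all three phenols, the chelated 5-OH included at 50 °C, as electron-poor aryl esters that resist trivalent iodine oxidants and SO3 and lower the migratory aptitude of ring B; no stereocentre is involved.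

Step 2
Reactants: 2 4',5,7-tri-O-acetylapigenin
Product: 4 triethylammonium 4',5,7-tri-O-acetylkaempferol 3-O-sulfate, via cis-2,3-cyclic sulfate 3 (not isolated)
Conditions: PhIO and SO3·DMF (1.5 equiv each), 4 Å MS, CH2Cl2, −40 °C, 30 min; add 2, −40 → 20 °C; then Et3N (3 equiv), 0 °C; SiO2 (CH2Cl2/MeOH/Et3N)
Reagents that add atoms: iodosylbenzene, O=Ic1ccccc1; sulfur trioxide–DMF complex, O=S(=O)=O.CN(C)C=O; triethylamine, CCN(CC)CC
Why: Proposed new method: the zwitterion PhI(+)–OSO3(−) made in the flask is attacked by C3 (the nucleophilic β-carbon of the ring C enol ether), the resulting 2-aryl oxocarbenium ion is capped at C2 by the tethered sulfate, intramolecular SN2 displacement of the iodobenzene hypernucleofuge at C3 then forms the key C3–O bond and closes the racemic cis cyclic sulfate 3, and its ketal-type C2–O bond ionises at once so that Et3N removes the acidic H3 (E1-type ring opening), erasing both transient stereocentres and restoring the pyranone as enol sulfate 4; the closest known reaction types are the one-step conversion of simple alkenes into 1,2-cyclic sulfates by iodosylbenzene–SO3 adducts and the 2,3-dioxygenation of flavones by trivalent iodine reagents in methanol, neither of which has been shown as a C–H sulfatoxylation of a flavone or other enone.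

Step 3
Reactants: 4 triethylammonium 4',5,7-tri-O-acetylkaempferol 3-O-sulfate
Product: 6 kaempferol 3-O-sulfate (target), via potassium kaempferol 3-O-sulfate 5 (not isolated)
Conditions: K2CO3 (3 equiv), MeOH, Ar, 0 → 20 °C; evaporate; 1 M HCl to pH 2, 0 °C; C18 (H2O/MeCN, 0.1 % HCO2H), freeze-dry
Reagents that add atoms: none
Why: Zemplén-type base-mediated transesterification cleaves the three aryl acetates while the anionic sulfate monoester repels methoxide and survives, Et3N and MeOAc leave on evaporation, and a brief cold acidification with reverse-phase desalting replaces K+ by H+ before acid hydrolysis of the sulfate can compete; no stereocentre is involved.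

## Compound list
1 | apigenin (4',5,7-trihydroxyflavone) | O=c1cc(-c2ccc(O)cc2)oc2cc(O)cc(O)c12 | starting material
2 | 4',5,7-tri-O-acetylapigenin | CC(=O)Oc1ccc(cc1)-c1cc(=O)c2c(OC(C)=O)cc(OC(C)=O)cc2o1 | intermediate
3 | 4',5,7-triacetoxyflavanone-2,3-diyl cyclic sulfate, cis ring fusion, racemic (relative configuration drawn), not isolated | CC(=O)Oc1ccc(cc1)[C@]12Oc3cc(OC(C)=O)cc(OC(C)=O)c3C(=O)[C@H]1OS(=O)(=O)O2 | intermediate
4 | triethylammonium 4',5,7-tri-O-acetylkaempferol 3-O-sulfate | CC(=O)Oc1ccc(cc1)-c1oc2cc(OC(C)=O)cc(OC(C)=O)c2c(=O)c1OS(=O)(=O)[O-].CC[NH+](CC)CC | intermediate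
5 | potassium kaempferol 3-O-sulfate, not isolated (bench-stable storage form if wanted) | O=c1c(OS(=O)(=O)[O-])c(-c2ccc(O)cc2)oc2cc(O)cc(O)c12.[K+] | intermediate
6 | kaempferol 3-O-sulfate (hydrogen sulfate form, achiral) | O=c1c(OS(=O)(=O)O)c(-c2ccc(O)cc2)oc2cc(O)cc(O)c12 | target

## Step count and risks
Total step count: 3. Longest linear sequence: 3.

**Step 2 (proposed new step, highest risk).**
- (a) SO3 or the iodine reagent may bind the C4 carbonyl oxygen and turn ring C into an unreactive 4-oxy-flavylium species.
- (b) After capture at C2, ring B may migrate from C2 to C3 as PhI leaves, giving isoflavone-type products.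
- (c) Ring A may be attacked to give a diaryliodonium salt.
- Fallback, all known chemistry, sets out from 2 and comes back at 4. Epoxidise the C2=C3 bond of 2 with dimethyldioxirane (acetone/CH2Cl2, 0 → 20 °C) to racemic 4',5,7-triacetoxy-2,3-epoxyflavanone F1. Isomerise this with catalytic p-TsOH to 4',5,7-tri-O-acetylkaempferol F2. O-sulfate its only free hydroxyl with SO3·NEt3 (DMF, 40 °C), which gives the triethylammonium salt 4 directly.

**Step 3.**
- The electron-rich free flavonoid may degrade in base.
- The 3-sulfate may hydrolyse during acidification.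
- Fallback sets out from 1 and comes back at 6, replacing base-labile esters with groups removed by neutral hydrogenolysis. Acylate 1 with CbzCl (Et3N, DMAP, CH2Cl2) to 4',5,7-tris-O-(benzyloxycarbonyl)apigenin F3. Treat F3 under the step 2 conditions, passing through its transient cis-2,3-cyclic sulfate F4, to reach triethylammonium 4',5,7-tris-O-(benzyloxycarbonyl)kaempferol 3-O-sulfate F5. Hydrogenolyse (H2 1 atm, Pd/C, THF/MeOH) to triethylammonium kaempferol 3-O-sulfate F6. Pass a cold aqueous solution through a sulfonic acid resin in its H+ form and freeze-dry to obtain 6, with no base and no mineral acid used.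

**Step 1 (lowest risk).**
- The chelated 5-OH may acetylate incompletely.
- The 5-OAc may fall off on handling, feeding a free phenol to the oxidant.
- Fallback sets out from 1 and comes back at 5, changing the protecting group class to carbonates installed with a more reactive acyl chloride. Treat 1 with ClCO2Me (Et3N, DMAP, CH2Cl2) to give 4',5,7-tris-O-(methoxycarbonyl)apigenin F7. The step 2 conditions convert F7, through its transient cis-2,3-cyclic sulfate F8, into triethylammonium 4',5,7-tris-O-(methoxycarbonyl)kaempferol 3-O-sulfate F9. K2CO3/MeOH then strips the carbonates to give 5, which is acidified as in step 3.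

## Further compounds
F1 | step 2 | 4',5,7-triacetoxy-2,3-epoxyflavanone, racemic | CC(=O)Oc1ccc(cc1)[C@]12Oc3cc(OC(C)=O)cc(OC(C)=O)c3C(=O)[C@H]1O2
F2 | step 2 | 4',5,7-tri-O-acetylkaempferol | CC(=O)Oc1ccc(cc1)-c1oc2cc(OC(C)=O)cc(OC(C)=O)c2c(=O)c1O
F3 | step 3 | 4',5,7-tris-O-(benzyloxycarbonyl)apigenin | O=C(OCc1ccccc1)Oc1ccc(cc1)-c1cc(=O)c2c(OC(=O)OCc3ccccc3)cc(OC(=O)OCc3ccccc3)cc2o1
F4 | step 3 | cis-2,3-cyclic sulfate of the tris-Cbz flavanone-2,3-diol, racemic, transient | O=C(OCc1ccccc1)Oc1ccc(cc1)[C@]12Oc3cc(OC(=O)OCc4ccccc4)cc(OC(=O)OCc4ccccc4)c3C(=O)[C@H]1OS(=O)(=O)O2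
F5 | step 3 | triethylammonium 4',5,7-tris-O-(benzyloxycarbonyl)kaempferol 3-O-sulfate | O=C(OCc1ccccc1)Oc1ccc(cc1)-c1oc2cc(OC(=O)OCc3ccccc3)cc(OC(=O)OCc3ccccc3)c2c(=O)c1OS(=O)(=O)[O-].CC[NH+](CC)CC
F6 | step 3 | triethylammonium kaempferol 3-O-sulfate | O=c1c(OS(=O)(=O)[O-])c(-c2ccc(O)cc2)oc2cc(O)cc(O)c12.CC[NH+](CC)CC
F7 | step 1 | 4',5,7-tris-O-(methoxycarbonyl)apigenin | COC(=O)Oc1ccc(cc1)-c1cc(=O)c2c(OC(=O)OC)cc(OC(=O)OC)cc2o1
F8 | step 1 | cis-2,3-cyclic sulfate of the tris(methyl carbonate) flavanone-2,3-diol, racemic, transient | COC(=O)Oc1ccc(cc1)[C@]12Oc3cc(OC(=O)OC)cc(OC(=O)OC)c3C(=O)[C@H]1OS(=O)(=O)O2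
F9 | step 1 | triethylammonium 4',5,7-tris-O-(methoxycarbonyl)kaempferol 3-O-sulfate | COC(=O)Oc1ccc(cc1)-c1oc2cc(OC(=O)OC)cc(OC(=O)OC)c2c(=O)c1OS(=O)(=O)[O-].CC[NH+](CC)CC
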